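**Retrosynthetic overview**
1. Target 16 ⇐ 15 (selective removal of the 15-O-acetyl) ⇐ 13 (exocyclic C8=C17 from the 8α-ol) ⇐ 12 (C15–O bond by 1,3-shift of the tertiary allylic 13-acetate).
2. Ring A of 12 ⇐ 10 ⇐ 8 ⇐ 7: C18 acid from C18–OH; 3α-oxygen from the 3-ketone by equatorial hydride delivery.
3. Key bond: C18–O of 7, by imine-directed copper hydroxylation of the equatorial 4α-methyl of 3-oxosclareol 3 (the new step; it fixes C4).
4. 3 ⇐ 2 ⇐ 1: C3–O by enzymatic C–H hydroxylation of (−)-sclareol.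
5. No ring is formed: both rings, all twenty skeletal carbons and the C5, C9 and C10 centres come from sclareol; only C–O bonds (C3, C18, C15) and two C=C bonds are made.

The target is read as the normal-series labdane 3α-acetoxy-15-hydroxylabda-8(17),13E-dien-18-oic acid (4α-CO2H = C18, 4β-CH3 = C19; 5α-H, 9α-H, 10β-CH3). Labdane numbering is used throughout.

Assumption: the C3-hydroxylating cytochrome P450 BM3 variant is taken as available by expression in E. coli; everything else is a catalogue chemical, and (−)-sclareol is the only chiral starting material.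

**Step 1**
Reactants: 1 (−)-sclareol, (13R)-labd-14-ene-8α,13-diol
Product: 2 3β-hydroxysclareol, (13R)-labd-14-ene-3β,8α,13-triol
Conditions: engineered cytochrome P450 BM3 (CYP102A1) C3-hydroxylase variant (clarified E. coli lysate), NADP+ (cat.), glucose dehydrogenase, D-glucose, air, KPi buffer pH 8.0 / EtOH 95:5, 25 °C
Reagents that add atoms: dioxygen, O=O
Why: Enzymatic C–H hydroxylation (P450 monooxygenation, hydrogen abstraction/oxygen rebound with retention): BM3 variants of the sclareolide-hydroxylating family accept sclareol and oxidise the equatorial C3–H of ring A, giving the 3β-alcohol and leaving the tertiary alcohols and the vinyl group untouched.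

**Step 2**
Reactants: 2 3β-hydroxysclareol
Product: 3 3-oxosclareol, (13R)-8α,13-dihydroxylabd-14-en-3-one
Conditions: Dess–Martin periodinane (1.3 equiv), NaHCO3, CH2Cl2, 0 °C → rt
Reagents that add atoms: none
Why: Dess–Martin oxidation touches only the secondary alcohol (the two tertiary alcohols cannot be oxidised), which removes the enzyme-set 3β centre so that C3 can be reset as 3α and provides the carbonyl that directs step 3.

**Step 3**
Reactants: 3 3-oxosclareol; 4 2-picolylamine
Product: 7 18-hydroxy-3-oxosclareol, (13R)-8α,13,18-trihydroxylabd-14-en-3-one (4α-CH2OH, 4β-CH3), via picolyl imine 5 (not isolated), via 18-hydroxy imine 6 (not isolated)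
Conditions: a) 4 (1.2 equiv), PPTS (5 mol%), 4 Å MS, PhMe, 80 °C, then evaporate; b) Cu(NO3)2·3H2O (1.0 equiv), Et3N (1 equiv), 30% aq. H2O2 (5 equiv), acetone, 0 °C → rt; c) sat. aq. Na4EDTA, then AcOH/NaOAc buffer pH 5, THF, rt
Reagents that add atoms: hydrogen peroxide, OO
Why: Proposed new method: imine-directed copper/hydrogen peroxide C–H hydroxylation (Schönecker-type) asked for the first time to oxidise a primary C–H of a gem-dimethyl group – the picolyl imine forms with its N-substituent anti to the quaternary C4, so the chelated divalent copper hydroperoxide lies in the imine plane on the C4 side, O–O homolysis gives a copper-bound oxyl that abstracts hydrogen through a seven-membered transition state from the only carbon held in that plane, the equatorial 4α-methyl (C18; the axial 4β-methyl and the axial H-5α are out of reach), and rebound plus imine hydrolysis gives the β-hydroxy ketone, which sets the C4 stereocentre; the closest known reaction is the 12β-hydroxylation of 17-oxo steroids through the same imine, where the in-plane methylene reacts and the axial angular methyl and axial methine do not.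

**Step 4**
Reactants: 7 18-hydroxy-3-oxosclareol
Product: 8 (13R)-labd-14-ene-3α,8α,13,18-tetraol
Conditions: LiBH(s-Bu)3 (L-Selectride, 4 equiv), THF, −78 °C; MeOH, then aq. NH4Cl
Reagents that add atoms: none
Why: Diastereoselective ketone reduction with a bulky trialkylborohydride: hydride enters along the equatorial trajectory (the axial approach past H-1α and H-5α is blocked for a reagent of this size), as in the reduction of 4,4-disubstituted 3-oxo terpenoids to their axial alcohols, which sets C3 as 3α (3R).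

**Step 5**
Reactants: 8 (13R)-labd-14-ene-3α,8α,13,18-tetraol
Product: 10 (13R)-3α,8α,13-trihydroxylabd-14-en-18-oic acid, via C18 aldehyde 9 (not isolated)
Conditions: TEMPO (0.2 equiv), PhI(OAc)2 (2.5 equiv), MeCN / pH 7 phosphate buffer 1:1, rt
Reagents that add atoms: water, O
Why: Oxoammonium (TEMPO) oxidation is selective for the primary C18 alcohol over the hindered axial secondary 3α-OH and the tertiary alcohols (as in the known selective oxidation of the equatorial 4α-CH2OH of 3-hydroxy triterpenoids), and the aldehyde hydrate is carried on to the acid in the aqueous medium.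

**Step 6**
Reactants: 10 (13R)-3α,8α,13-trihydroxylabd-14-en-18-oic acid
Product: 12 (13R)-3α,13-diacetoxy-8α-hydroxylabd-14-en-18-oic acid, via mixed anhydride 11 (not isolated)
Conditions: Ac2O (5 equiv), DMAP (0.2 equiv), Et3N, CH2Cl2, 0 °C → rt (monitored); then aq. NaHCO3/THF, rt; 5% citric acid
Reagents that add atoms: acetic anhydride, CC(=O)OC(C)=O
Why: DMAP-catalysed (Steglich-type) acylation acetylates the secondary 3α-OH and the open-chain tertiary allylic 13-OH (linalool-like), while the ring 8α-OH, flanked by C9 and the angular methyl, is the slowest and is left free; the mixed anhydride at C18 is cleaved at its unhindered acetyl carbonyl in the bicarbonate work-up.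

**Step 7**
Reactants: 12 (13R)-3α,13-diacetoxy-8α-hydroxylabd-14-en-18-oic acid
Product: 13 (13E)-3α,15-diacetoxy-8α-hydroxylabd-13-en-18-oic acid
Conditions: PdCl2(MeCN)2 (5 mol%), THF, rt
Reagents that add atoms: none
Why: Divalent-palladium-catalysed [3,3] allylic acetate transposition (cyclisation-induced rearrangement through a six-membered acetoxonium intermediate) forms the C15–O bond and is driven to the trisubstituted primary allylic acetate; the chair-like intermediate with the C12 chain equatorial gives mainly the 13E alkene, and the minor 13Z isomer is removed by chromatography.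

**Step 8**
Reactants: 13 (13E)-3α,15-diacetoxy-8α-hydroxylabd-13-en-18-oic acid
Product: 15 (13E)-3α,15-diacetoxylabda-8(17),13-dien-18-oic acid, via 8-O-chlorosulfite 14 (not isolated)
Conditions: SOCl2 (2 equiv), pyridine, CH2Cl2, −78 °C; then aq. NaHCO3/THF, rt; 5% citric acid
Reagents that add atoms: none
Why: Dehydration of an equatorial tertiary alcohol through its chlorosulfite (E2 with pyridine): no ring hydrogen is anti-periplanar to the equatorial C8–O bond, so a C17 methyl hydrogen is removed and the exocyclic 8(17)-alkene results; any acyl chloride formed at the hindered C18 acid is hydrolysed in the bicarbonate work-up.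

**Step 9**
Reactants: 15 (13E)-3α,15-diacetoxylabda-8(17),13-dien-18-oic acid
Product: 16 (13E)-3α-acetoxy-15-hydroxylabda-8(17),13-dien-18-oic acid (target)
Conditions: K2CO3 (1.5 equiv), MeOH, 0 °C; then 5% citric acid
Reagents that add atoms: none
Why: Base-catalysed transesterification (Zemplén-type methanolysis) is far faster at the unhindered primary allylic 15-acetate than at the axial, neopentyl-type 3α-acetate sitting next to the carboxylate, so only the 15-OH is freed.

**Compound list**
1 | (−)-sclareol, (13R)-labd-14-ene-8α,13-diol | C[C@@]1(O)CC[C@@H]2[C@](C)(CCCC2(C)C)[C@H]1CC[C@@](C)(O)C=C | starting material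
2 | 3β-hydroxysclareol, (13R)-labd-14-ene-3β,8α,13-triol | C[C@@]1(O)CC[C@@H]2[C@](C)(CC[C@H](O)C2(C)C)[C@H]1CC[C@@](C)(O)C=C | intermediate
3 | 3-oxosclareol, (13R)-8α,13-dihydroxylabd-14-en-3-one | C[C@@]1(O)CC[C@@H]2[C@](C)(CCC(=O)C2(C)C)[C@H]1CC[C@@](C)(O)C=C | intermediate
4 | 2-picolylamine, 2-(aminomethyl)pyridine | NCc1ccccn1 | starting material
5 | (E)-N-(pyridin-2-ylmethyl) imine of 3 at C3, picolyl group anti to C4 | C[C@@]1(O)CC[C@@H]2[C@](C)(CC/C(=N\Cc3ccccn3)C2(C)C)[C@H]1CC[C@@](C)(O)C=C | intermediate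
6 | 18-hydroxy derivative of imine 5 (4α-CH2OH, 4β-CH3) | C[C@@]1(O)CC[C@@H]2[C@](C)(CC/C(=N\Cc3ccccn3)[C@@]2(C)CO)[C@H]1CC[C@@](C)(O)C=C | intermediate
7 | 18-hydroxy-3-oxosclareol, (13R)-8α,13,18-trihydroxylabd-14-en-3-one | C[C@@]1(O)CC[C@@H]2[C@](C)(CCC(=O)[C@@]2(C)CO)[C@H]1CC[C@@](C)(O)C=C | intermediate
8 | (13R)-labd-14-ene-3α,8α,13,18-tetraol | C[C@@]1(O)CC[C@@H]2[C@](C)(CC[C@@H](O)[C@@]2(C)CO)[C@H]1CC[C@@](C)(O)C=C | intermediate
9 | (13R)-3α,8α,13-trihydroxylabd-14-en-18-al | C[C@@]1(O)CC[C@@H]2[C@](C)(CC[C@@H](O)[C@@]2(C)C=O)[C@H]1CC[C@@](C)(O)C=C | intermediate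
10 | (13R)-3α,8α,13-trihydroxylabd-14-en-18-oic acid | C[C@@]1(O)CC[C@@H]2[C@](C)(CC[C@@H](O)[C@@]2(C)C(=O)O)[C@H]1CC[C@@](C)(O)C=C | intermediate
11 | mixed acetic anhydride of 12 at the C18 carboxyl | C[C@@]1(O)CC[C@@H]2[C@](C)(CC[C@@H](OC(C)=O)[C@@]2(C)C(=O)OC(C)=O)[C@H]1CC[C@@](C)(OC(C)=O)C=C | intermediate
12 | (13R)-3α,13-diacetoxy-8α-hydroxylabd-14-en-18-oic acid | C[C@@]1(O)CC[C@@H]2[C@](C)(CC[C@@H](OC(C)=O)[C@@]2(C)C(=O)O)[C@H]1CC[C@@](C)(OC(C)=O)C=C | intermediate
13 | (13E)-3α,15-diacetoxy-8α-hydroxylabd-13-en-18-oic acid | C[C@@]1(O)CC[C@@H]2[C@](C)(CC[C@@H](OC(C)=O)[C@@]2(C)C(=O)O)[C@H]1CC/C(C)=C/COC(C)=O | intermediate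
14 | 8-O-chlorosulfite of 13 | C[C@@]1(OS(=O)Cl)CC[C@@H]2[C@](C)(CC[C@@H](OC(C)=O)[C@@]2(C)C(=O)O)[C@H]1CC/C(C)=C/COC(C)=O | intermediate
15 | (13E)-3α,15-diacetoxylabda-8(17),13-dien-18-oic acid | C=C1CC[C@@H]2[C@](C)(CC[C@@H](OC(C)=O)[C@@]2(C)C(=O)O)[C@H]1CC/C(C)=C/COC(C)=O | intermediate
16 | (13E)-3α-acetoxy-15-hydroxylabda-8(17),13-dien-18-oic acid | C=C1CC[C@@H]2[C@](C)(CC[C@@H](OC(C)=O)[C@@]2(C)C(=O)O)[C@H]1CC/C(C)=C/CO | target

**Step count and risks**
Total steps: 9. Longest linear sequence: 9 (fully linear from sclareol).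

Step 3 is the most likely to fail. A primary C–H is about 3 kcal/mol stronger than the methylene C–H bonds for which this copper hydroxylation is established. Decay of the copper hydroperoxide, oxidation of the picolyl CH2, or loss of formaldehyde from the product alkoxide may win. The fallback uses known chemistry, sets out from 3 and returns at 13. It masks the side chain first and directs the C–H functionalisation from the alcohol instead of the ketone. DMAP-catalysed acetylation of the 13-OH gives 13-O-acetyl-3-oxosclareol F1. PdCl2(MeCN)2 shifts the acetate to give (13E)-15-acetoxy-8α-hydroxylabd-13-en-3-one F2. LiBH(s-Bu)3 gives (13E)-15-acetoxylabd-13-ene-3α,8α-diol F3. Et2SiH2 with [Ir(cod)OMe]2 gives the 3-O-diethylhydrosilyl ether F4. [Ir(cod)OMe]2 with 3,4,7,8-tetramethyl-1,10-phenanthroline and norbornene (THF, 100 °C) closes F4 onto the gauche equatorial C18 methyl to give the oxasilolane F5 (hydroxyl-directed C–H silylation). Tamao–Fleming oxidation (H2O2, KHCO3, THF–MeOH, rt) gives (13E)-15-acetoxylabd-13-ene-3α,8α,18-triol F6. TEMPO/PhI(OAc)2 in wet MeCN takes C18 through (13E)-15-acetoxy-3α,8α-dihydroxylabd-13-en-18-al F7 to (13E)-15-acetoxy-3α,8α-dihydroxylabd-13-en-18-oic acid F8. Ac2O/DMAP then acetylates the 3α-OH, and bicarbonate cleavage of the mixed acetic anhydride of 13 F9 gives 13.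

Step 5 may stall at the hindered neopentyl aldehyde, or the β-hydroxy aldehyde may undergo retro-aldol opening of ring A. The fallback sets out from 8 and returns at 12. The oxidation is stopped at aldehyde 9 (TEMPO, PhI(OAc)2 1.1 equiv, dry CH2Cl2). The 3α- and 13-hydroxyls are acetylated (Ac2O, DMAP, Et3N) to give (13R)-3α,13-diacetoxy-8α-hydroxylabd-14-en-18-al F10, in which retro-aldol is no longer possible. Pinnick oxidation (NaClO2, NaH2PO4, 2-methyl-2-butene, t-BuOH/H2O) then gives 12 directly.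

Step 6 depends on a rate difference between two tertiary alcohols (13-OH faster than 8α-OH) that I have not seen demonstrated on sclareol itself; over-acetylation at O8 would block step 8. The fallback sets out from 10 and returns at 15. It gives up the free 8-OH and uses an acetate syn-elimination instead. Exhaustive acetylation with AcCl/N,N-dimethylaniline (the standard way to diacetylate sclareol) gives, through the mixed acetic anhydride of F12 F11 and bicarbonate work-up, (13R)-3α,8α,13-triacetoxylabd-14-en-18-oic acid F12. PdCl2(MeCN)2 gives (13E)-3α,8α,15-triacetoxylabd-13-en-18-oic acid F13. Thermal elimination of the tertiary 8α-acetate (2,4,6-collidine, 170 °C) gives 15. This elimination is less regioselective than step 8, so the ring-alkene isomers must be removed on AgNO3-impregnated silica.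

**Further compounds**
F1 | step 3 | 13-O-acetyl-3-oxosclareol, (13R)-13-acetoxy-8α-hydroxylabd-14-en-3-one | C[C@@]1(O)CC[C@@H]2[C@](C)(CCC(=O)C2(C)C)[C@H]1CC[C@@](C)(OC(C)=O)C=C
F2 | step 3 | (13E)-15-acetoxy-8α-hydroxylabd-13-en-3-one | C[C@@]1(O)CC[C@@H]2[C@](C)(CCC(=O)C2(C)C)[C@H]1CC/C(C)=C/COC(C)=O
F3 | step 3 | (13E)-15-acetoxylabd-13-ene-3α,8α-diol | C[C@@]1(O)CC[C@@H]2[C@](C)(CC[C@@H](O)C2(C)C)[C@H]1CC/C(C)=C/COC(C)=O
F4 | step 3 | 3-O-diethylhydrosilyl ether of F3 | C[C@@]1(O)CC[C@@H]2[C@](C)(CC[C@@H](O[SiH](CC)CC)C2(C)C)[C@H]1CC/C(C)=C/COC(C)=O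
F5 | step 3 | oxasilolane of F3 (five-membered ring O3–SiEt2–C18–C4–C3) | C[C@@]1(O)CC[C@@H]2[C@](C)(CC[C@H]3O[Si](CC)(CC)C[C@]32C)[C@H]1CC/C(C)=C/COC(C)=O
F6 | step 3 | (13E)-15-acetoxylabd-13-ene-3α,8α,18-triol | C[C@@]1(O)CC[C@@H]2[C@](C)(CC[C@@H](O)[C@@]2(C)CO)[C@H]1CC/C(C)=C/COC(C)=O
F7 | step 3 | (13E)-15-acetoxy-3α,8α-dihydroxylabd-13-en-18-al | C[C@@]1(O)CC[C@@H]2[C@](C)(CC[C@@H](O)[C@@]2(C)C=O)[C@H]1CC/C(C)=C/COC(C)=O
F8 | step 3 | (13E)-15-acetoxy-3α,8α-dihydroxylabd-13-en-18-oic acid | C[C@@]1(O)CC[C@@H]2[C@](C)(CC[C@@H](O)[C@@]2(C)C(=O)O)[C@H]1CC/C(C)=C/COC(C)=O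
F9 | step 3 | mixed acetic anhydride of 13 | C[C@@]1(O)CC[C@@H]2[C@](C)(CC[C@@H](OC(C)=O)[C@@]2(C)C(=O)OC(C)=O)[C@H]1CC/C(C)=C/COC(C)=O
F10 | step 5 | (13R)-3α,13-diacetoxy-8α-hydroxylabd-14-en-18-al | C[C@@]1(O)CC[C@@H]2[C@](C)(CC[C@@H](OC(C)=O)[C@@]2(C)C=O)[C@H]1CC[C@@](C)(OC(C)=O)C=C
F11 | step 6 | mixed acetic anhydride of F12 | C[C@@]1(OC(C)=O)CC[C@@H]2[C@](C)(CC[C@@H](OC(C)=O)[C@@]2(C)C(=O)OC(C)=O)[C@H]1CC[C@@](C)(OC(C)=O)C=C
F12 | step 6 | (13R)-3α,8α,13-triacetoxylabd-14-en-18-oic acid | C[C@@]1(OC(C)=O)CC[C@@H]2[C@](C)(CC[C@@H](OC(C)=O)[C@@]2(C)C(=O)O)[C@H]1CC[C@@](C)(OC(C)=O)C=C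
F13 | step 6 | (13E)-3α,8α,15-triacetoxylabd-13-en-18-oic acid | C[C@@]1(OC(C)=O)CC[C@@H]2[C@](C)(CC[C@@H](OC(C)=O)[C@@]2(C)C(=O)O)[C@H]1CC/C(C)=C/COC(C)=O
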